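**Plan**
1. The target is read as a tetramer (units 1 to 4 from the top); after removal of sixteen benzyl ethers and two C8 bromines, the first cut is C4(unit 2)–C8(unit 3), giving a top-dimer C4 thioether and a bottom-dimer nucleophile.
2. The bottom dimer is cut at C4–C4a in both rings C: in units 3 and 4 this bond ties ring A to a carbon whose neighbour C3 carries oxygen, and in unit 3 the C4 aryl group lies trans to the C3 hydroxyl, the pattern left when an arene opens a trans oxirane from the back; both C3–C4 pairs are therefore traced back to oxiranes in one open-chain bis(aryl ether).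
3. Forward, bottom half: salicylaldehyde → hydroxychalcone → Mitsunobu ether with a resolved epoxy carbinol (unit 4 side chain) → enone epoxidation → ketone reduction → Mitsunobu ether with phloroglucinol dibenzyl ether → one acid treatment closes ring C of unit 3, then ring C of unit 4.
4. Forward, top half: benzylated, C8-brominated catechin (C4 ether) alkylates C6 of benzylated, C8-brominated epicatechin (C4 thioether kept); silver then ionises the thioether to bond C8 of unit 3, and hydrogenolysis ends the route.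
5. Stereochemistry: unit 4 C2/C3 from a Sharpless kinetic resolution plus Mitsunobu inversion; unit 3 C3/C4 from a poly-L-leucine epoxidation, C2 from anti-selective ketone reduction plus Mitsunobu inversion, C4 by inversion in the cyclisation; units 1 and 2 from (+)-catechin and (−)-epicatechin; both interflavan centres by attack trans to the C3 hydroxyl.

Key step: step 9

Assumption: the benzyl ethers 1, 3 and 5 are taken as purchasable; each is otherwise one benzylation away from phloroglucinol, 3',4'-dihydroxyacetophenone or 3,4-dihydroxybenzaldehyde.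

**Route**

Step 1
Reactants: 1 3,5-bis(benzyloxy)phenol
Product: 2 4,6-bis(benzyloxy)-2-hydroxybenzaldehyde
Conditions: MgCl2, Et3N, (CH2O)n, MeCN, reflux; aq HCl
Reagents that add atoms: paraformaldehyde, C=O
Why: Casnati–Skattebøl ortho-formylation, in which the magnesium phenoxide delivers formaldehyde to the ortho carbon and a second equivalent oxidises the benzylic alkoxide; the two ortho carbons of 1 are equivalent, so a single salicylaldehyde should form.

Step 2
Reactants: 2 4,6-bis(benzyloxy)-2-hydroxybenzaldehyde; 3 1-[3,4-bis(benzyloxy)phenyl]ethan-1-one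
Product: 4 (E)-1-[3,4-bis(benzyloxy)phenyl]-3-[4,6-bis(benzyloxy)-2-hydroxyphenyl]prop-2-en-1-one
Conditions: KOH, EtOH–THF, rt to 40 °C; AcOH to pH 6
Reagents that add atoms: none
Why: Claisen–Schmidt aldol condensation, in which the enolate of 3 adds to the aldehyde and the aldol loses water by E1cB to the conjugated E-enone, the mild acid quench avoiding ring closure to a flavylium salt.

Step 3
Reactants: 5 3,4-bis(benzyloxy)benzaldehyde
Product: 6 rac-1-[3,4-bis(benzyloxy)phenyl]prop-2-en-1-ol
Conditions: CH2=CHMgBr, THF, 0 °C; aq NH4Cl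
Reagents that add atoms: vinylmagnesium bromide, C=C[Mg]Br
Why: Grignard 1,2-addition of the vinyl nucleophile to the aryl aldehyde gives the racemic secondary allylic alcohol that the resolution needs.

Step 4
Reactants: 6 rac-1-[3,4-bis(benzyloxy)phenyl]prop-2-en-1-ol
Product: 7 (S)-[3,4-bis(benzyloxy)phenyl][(2R)-oxiran-2-yl]methanol (erythro)
Conditions: Ti(OiPr)4 (0.1 equiv), L-(+)-DIPT (0.15 equiv), TBHP (0.6 equiv), 4 Å MS, CH2Cl2, −20 °C
Reagents that add atoms: tert-butyl hydroperoxide, CC(C)(C)OO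
Why: Sharpless kinetic resolution, in which the L-(+)-tartrate complex epoxidises the (R)-enantiomer of 6 fast and on the face that gives the erythro epoxy alcohol, so stopping below half conversion should set both centres of 7 and leave the (S)-enantiomer of 6 unreacted.

Step 5
Reactants: 4 (E)-1-[3,4-bis(benzyloxy)phenyl]-3-[4,6-bis(benzyloxy)-2-hydroxyphenyl]prop-2-en-1-one; 7 (S)-[3,4-bis(benzyloxy)phenyl][(2R)-oxiran-2-yl]methanol
Product: 8 (E)-1-[3,4-bis(benzyloxy)phenyl]-3-[2,4-bis(benzyloxy)-6-{(R)-[3,4-bis(benzyloxy)phenyl][(2R)-oxiran-2-yl]methoxy}phenyl]prop-2-en-1-one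
Conditions: PPh3, DIAD, toluene, 0 °C to rt
Reagents that add atoms: none
Why: Mitsunobu etherification, in which the phenol of 4 displaces the oxyphosphonium of the secondary carbinol by SN2 and inverts it to the R ether (threo to the oxirane, as a 2,3-cis flavan requires), the oxirane and the enone being spectators in the neutral medium.

Step 6
Reactants: 8 (E)-enone ether from step 5
Product: 9 [3,4-bis(benzyloxy)phenyl]{(2R,3S)-3-[2,4-bis(benzyloxy)-6-{(R)-[3,4-bis(benzyloxy)phenyl][(2R)-oxiran-2-yl]methoxy}phenyl]oxiran-2-yl}methanone (trans epoxy ketone)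
Conditions: poly-L-leucine, 30% aq H2O2, NaOH, Bu4NBr, toluene, rt
Reagents that add atoms: hydrogen peroxide, OO
Why: Juliá–Colonna (Weitz–Scheffer type) nucleophilic epoxidation, in which hydroperoxide adds to the enone β-carbon inside the poly-L-leucine helix and the enolate closes to the trans oxirane, so that the catalyst rather than the remote ether centre should set the 2R,3S configuration.

Step 7
Reactants: 9 trans epoxy ketone from step 6
Product: 10 (S)-[3,4-bis(benzyloxy)phenyl]{(2S,3S)-3-[2,4-bis(benzyloxy)-6-{(R)-[3,4-bis(benzyloxy)phenyl][(2R)-oxiran-2-yl]methoxy}phenyl]oxiran-2-yl}methanol (erythro carbinol, trans oxirane)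
Conditions: NaBH4, CeCl3·7H2O, MeOH–THF, −78 °C; cold aq NaHCO3
Reagents that add atoms: none
Why: Luche-type 1,2-reduction of an α,β-epoxy ketone should give the erythro (anti) carbinol, the low temperature and basic quench sparing the electron-rich benzylic oxirane.

Step 8
Reactants: 10 erythro epoxy carbinol from step 7; 1 3,5-bis(benzyloxy)phenol
Product: 11 (2R,3S)-2-{(R)-[3,4-bis(benzyloxy)phenyl][3,5-bis(benzyloxy)phenoxy]methyl}-3-[2,4-bis(benzyloxy)-6-{(R)-[3,4-bis(benzyloxy)phenyl][(2R)-oxiran-2-yl]methoxy}phenyl]oxirane (open-chain bis-epoxide bis(aryl ether))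
Conditions: PPh3, DIAD, toluene, 0 °C; quick filtration through Et3N-deactivated silica, used at once
Reagents that add atoms: none
Why: Mitsunobu etherification, in which phenol 1 displaces the activated carbinol with inversion to the R aryl ether (threo to the internal oxirane), the β-oxygen of the oxirane disfavouring ionisation of the benzylic carbinol and the neutral medium sparing both oxiranes.

Step 9
Reactants: 11 open-chain bis-epoxide bis(aryl ether)
Product: 13 octa-O-benzyl epicatechin-(4β→8)-epicatechin (5,7,3',4'-tetra-O-benzyl on each unit, both 3-hydroxyls free), via pendant-oxirane 4β-arylflavan-3-ol 12 (not isolated)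
Conditions: BF3·OEt2 (0.3 equiv), CH2Cl2 (2 mM, slow addition of 11), −78 to −20 °C; Et3N quench
Reagents that add atoms: none
Why: BF3 first activates the internal oxirane, whose C–O bond at the carbon bearing the 2,4,6-trioxygenated ring is the weakest, and an ortho carbon of the 3,5-bis(benzyloxy)phenyl ether attacks that carbon from the side opposite the leaving oxygen to give 12; on warming, the terminal oxirane is opened at its CH2 by the one free ortho carbon of the same trioxygenated ring (ring A of unit 4), and each rearomatisation returns the proton that frees the catalyst. The closest known reaction type is the intramolecular Friedel–Crafts epoxy–arene cyclisation of aryl glycidyl ethers to chroman-3-ols and of aryl 3-arylglycidyl ethers to trans-4-arylchroman-3-ols, here run twice in one flask. Both rings C close in the 6-endo mode: in unit 3 the benzylic carbon is the only oxirane carbon able to carry positive charge, and in unit 4 the unhindered primary carbon is attacked in preference to the secondary carbon, whose opening would give a 5-exo dihydrobenzofuran. The one new stereocentre, C4 of unit 3, is set by anti (invertive) opening of the trans oxirane, which places the aryl group trans to the C3 hydroxyl, while C2 and C3 of both units are carried over unchanged from 11. The step needs ring closure to outrun intermolecular arylation and must leave no regiochemical choice: the two ortho carbons of the symmetric phloroglucinol ether are equivalent, ring A of unit 4 has a single free ortho carbon, and high dilution with slow addition should keep the six-membered closures ahead of oligomerisation.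

Step 10
Reactants: 14 (+)-catechin
Product: 15 5,7,3',4'-tetra-O-benzyl-(+)-catechin
Conditions: BnBr, K2CO3, DMF, 0 °C to rt
Reagents that add atoms: benzyl bromide, BrCc1ccccc1
Why: Williamson etherification, in which the four phenoxides are alkylated while the far less acidic secondary 3-hydroxyl stays free.

Step 11
Reactants: 15 5,7,3',4'-tetra-O-benzyl-(+)-catechin
Product: 16 8-bromo-5,7,3',4'-tetra-O-benzylcatechin
Conditions: NBS, CH2Cl2, −78 °C to rt
Reagents that add atoms: N-bromosuccinimide, O=C1CCC(=O)N1Br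
Why: Electrophilic aromatic bromination goes to C8, the more accessible of the two free ring A carbons, and the bromine will keep this unit from acting as a C8 nucleophile later.

Step 12
Reactants: 16 8-bromo-5,7,3',4'-tetra-O-benzylcatechin
Product: 17 8-bromo-4β-(2-ethoxyethoxy)-5,7,3',4'-tetra-O-benzylcatechin
Conditions: DDQ, 2-ethoxyethanol, CH2Cl2, rt
Reagents that add atoms: 2-ethoxyethanol, CCOCCO
Why: DDQ benzylic oxidation removes hydride from C4 to a cation stabilised by the ring A oxygens, and the alcohol should add from the β face opposite the 2-aryl group, a configuration that is lost again when C4 is ionised in step 17.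

Step 13
Reactants: 18 (−)-epicatechin
Product: 19 5,7,3',4'-tetra-O-benzyl-(−)-epicatechin
Conditions: BnBr, K2CO3, DMF, 0 °C to rt
Reagents that add atoms: benzyl bromide, BrCc1ccccc1
Why: Williamson etherification of the four phenols, the secondary 3-hydroxyl remaining free as in step 10.

Step 14
Reactants: 19 5,7,3',4'-tetra-O-benzyl-(−)-epicatechin
Product: 20 8-bromo-5,7,3',4'-tetra-O-benzylepicatechin
Conditions: NBS, CH2Cl2, −78 °C to rt
Reagents that add atoms: N-bromosuccinimide, O=C1CCC(=O)N1Br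
Why: Electrophilic aromatic bromination at C8 blocks that carbon, so that C6 is the only ring A position left for the later interflavan bond.

Step 15
Reactants: 20 8-bromo-5,7,3',4'-tetra-O-benzylepicatechin
Product: 21 8-bromo-4β-(2-ethoxyethoxy)-5,7,3',4'-tetra-O-benzylepicatechin
Conditions: DDQ, 2-ethoxyethanol, CH2Cl2, rt
Reagents that add atoms: 2-ethoxyethanol, CCOCCO
Why: DDQ benzylic oxidation to the C4 cation followed by capture with the alcohol from the β face, opposite the cis 2-aryl and 3-hydroxyl groups, should give the 3,4-trans ether.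

Step 16
Reactants: 21 8-bromo-4β-(2-ethoxyethoxy)-5,7,3',4'-tetra-O-benzylepicatechin
Product: 22 4β-(benzylsulfanyl)-8-bromo-5,7,3',4'-tetra-O-benzylepicatechin
Conditions: BnSH (3 equiv), BF3·OEt2 (cat.), CH2Cl2, −78 to −40 °C
Reagents that add atoms: phenylmethanethiol, SCc1ccccc1
Why: Lewis-acid thiolysis of the benzylic ether, in which BF3 ionises the C4–O bond and the thiol adds to the cation trans to the 3-hydroxyl to give the 4β thioether, self-condensation being excluded by the C8 bromine and the excess thiol.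

Step 17
Reactants: 17 8-bromo-4β-(2-ethoxyethoxy)-5,7,3',4'-tetra-O-benzylcatechin; 22 4β-(benzylsulfanyl)-8-bromo-5,7,3',4'-tetra-O-benzylepicatechin
Product: 23 [8-bromo-5,7,3',4'-tetra-O-benzylcatechin]-(4α→6)-[4β-(benzylsulfanyl)-8-bromo-5,7,3',4'-tetra-O-benzylepicatechin]
Conditions: TMSOTf (cat.), CH2Cl2, −78 to −40 °C; 22 in threefold excess
Reagents that add atoms: none
Why: Cationic interflavan coupling (Friedel–Crafts alkylation) under orthogonal activation, in which the silyl triflate ionises the oxygen leaving group of 17 but not the thioether of 22, and the catechin C4 cation is attacked by C6 of 22, its only free ring A carbon, from the face trans to the 3-hydroxyl to set the 4α centre, the bromine on 17 and the excess of 22 holding back self-condensation.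

Step 18
Reactants: 23 top-dimer thioether from step 17; 13 octa-O-benzyl epicatechin-(4β→8)-epicatechin
Product: 24 hexadeca-O-benzyl derivative of the target with the top two units C8-brominated
Conditions: AgBF4, THF–CH2Cl2, 0 °C, dark; 13 in 1.5-fold excess
Reagents that add atoms: none
Why: Thiophilic activation, in which AgBF4 binds sulfur and releases the C4 cation of the epicatechin unit of 23, which is attacked by C8 of the upper unit of 13, the most nucleophilic and least hindered ring A carbon of the dimer, from the β face opposite the cis 2-aryl and 3-hydroxyl groups to set the 4β centre, while 23 has no free C8 and cannot add to itself.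

Step 19
Reactants: 24 protected tetramer from step 18
Product: 25 CNP0228086.1
Conditions: H2 (1 atm), Pd(OH)2/C, NaOAc, THF–MeOH–H2O, rt
Reagents that add atoms: none
Why: Catalytic hydrogenolysis cleaves the sixteen benzyl ethers and the two aryl C–Br bonds in one operation, the acetate taking up HBr so that the acid-labile interflavan bonds and all stereocentres stay untouched.

**Compound list**

1 | 3,5-bis(benzyloxy)phenol | Oc1cc(OCc2ccccc2)cc(OCc2ccccc2)c1 | starting material
2 | 4,6-bis(benzyloxy)-2-hydroxybenzaldehyde | O=Cc1c(O)cc(OCc2ccccc2)cc1OCc2ccccc2 | intermediate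
3 | 1-[3,4-bis(benzyloxy)phenyl]ethan-1-one | CC(=O)c1ccc(OCc2ccccc2)c(OCc2ccccc2)c1 | starting material
4 | (E)-1-[3,4-bis(benzyloxy)phenyl]-3-[4,6-bis(benzyloxy)-2-hydroxyphenyl]prop-2-en-1-one | O=C(/C=C/c1c(O)cc(OCc2ccccc2)cc1OCc2ccccc2)c1ccc(OCc2ccccc2)c(OCc2ccccc2)c1 | intermediate
5 | 3,4-bis(benzyloxy)benzaldehyde | O=Cc1ccc(OCc2ccccc2)c(OCc2ccccc2)c1 | starting material
6 | rac-1-[3,4-bis(benzyloxy)phenyl]prop-2-en-1-ol | C=CC(O)c1ccc(OCc2ccccc2)c(OCc2ccccc2)c1 | intermediate
7 | (S)-[3,4-bis(benzyloxy)phenyl][(2R)-oxiran-2-yl]methanol (erythro) | O[C@@H](c1ccc(OCc2ccccc2)c(OCc2ccccc2)c1)[C@H]1CO1 | intermediate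
8 | (E)-1-[3,4-bis(benzyloxy)phenyl]-3-[2,4-bis(benzyloxy)-6-{(R)-[3,4-bis(benzyloxy)phenyl][(2R)-oxiran-2-yl]methoxy}phenyl]prop-2-en-1-one | O=C(/C=C/c1c(OCc2ccccc2)cc(OCc2ccccc2)cc1O[C@H](c1ccc(OCc2ccccc2)c(OCc2ccccc2)c1)[C@H]1CO1)c1ccc(OCc2ccccc2)c(OCc2ccccc2)c1 | intermediate
9 | [3,4-bis(benzyloxy)phenyl]{(2R,3S)-3-[2,4-bis(benzyloxy)-6-{(R)-[3,4-bis(benzyloxy)phenyl][(2R)-oxiran-2-yl]methoxy}phenyl]oxiran-2-yl}methanone | O=C([C@@H]1O[C@H]1c1c(OCc2ccccc2)cc(OCc2ccccc2)cc1O[C@H](c1ccc(OCc2ccccc2)c(OCc2ccccc2)c1)[C@H]1CO1)c1ccc(OCc2ccccc2)c(OCc2ccccc2)c1 | intermediate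
10 | (S)-[3,4-bis(benzyloxy)phenyl]{(2S,3S)-3-[2,4-bis(benzyloxy)-6-{(R)-[3,4-bis(benzyloxy)phenyl][(2R)-oxiran-2-yl]methoxy}phenyl]oxiran-2-yl}methanol (erythro carbinol, trans oxirane) | O[C@@H](c1ccc(OCc2ccccc2)c(OCc2ccccc2)c1)[C@@H]1O[C@H]1c1c(OCc2ccccc2)cc(OCc2ccccc2)cc1O[C@H](c1ccc(OCc2ccccc2)c(OCc2ccccc2)c1)[C@H]1CO1 | intermediate
11 | (2R,3S)-2-{(R)-[3,4-bis(benzyloxy)phenyl][3,5-bis(benzyloxy)phenoxy]methyl}-3-[2,4-bis(benzyloxy)-6-{(R)-[3,4-bis(benzyloxy)phenyl][(2R)-oxiran-2-yl]methoxy}phenyl]oxirane | c1ccccc1COc1cc(OCc2ccccc2)cc(c1)O[C@H](c1ccc(OCc2ccccc2)c(OCc2ccccc2)c1)[C@@H]1O[C@H]1c1c(OCc2ccccc2)cc(OCc2ccccc2)cc1O[C@H](c1ccc(OCc2ccccc2)c(OCc2ccccc2)c1)[C@H]1CO1 | intermediate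
12 | 5,7,3',4'-tetra-O-benzyl-4β-[2,4-bis(benzyloxy)-6-{(R)-[3,4-bis(benzyloxy)phenyl][(2R)-oxiran-2-yl]methoxy}phenyl]epicatechin | c1ccccc1COc1cc(OCc2ccccc2)c2c(c1)O[C@H](c1ccc(OCc3ccccc3)c(OCc3ccccc3)c1)[C@H](O)[C@H]2c1c(OCc2ccccc2)cc(OCc2ccccc2)cc1O[C@H](c1ccc(OCc2ccccc2)c(OCc2ccccc2)c1)[C@H]1CO1 | intermediate
13 | octa-O-benzyl epicatechin-(4β→8)-epicatechin (both 3-hydroxyls free) | c1ccccc1COc1cc(OCc2ccccc2)c2c(c1)O[C@H](c1ccc(OCc3ccccc3)c(OCc3ccccc3)c1)[C@H](O)[C@H]2c1c(OCc2ccccc2)cc(OCc2ccccc2)c2c1O[C@H](c1ccc(OCc3ccccc3)c(OCc3ccccc3)c1)[C@H](O)C2 | intermediate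
14 | (+)-catechin | Oc1cc(O)c2c(c1)O[C@H](c1ccc(O)c(O)c1)[C@@H](O)C2 | starting material
15 | 5,7,3',4'-tetra-O-benzyl-(+)-catechin | c1ccccc1COc1cc(OCc2ccccc2)c2c(c1)O[C@H](c1ccc(OCc3ccccc3)c(OCc3ccccc3)c1)[C@@H](O)C2 | intermediate
16 | 8-bromo-5,7,3',4'-tetra-O-benzylcatechin | c1ccccc1COc1cc(OCc2ccccc2)c2c(c1Br)O[C@H](c1ccc(OCc3ccccc3)c(OCc3ccccc3)c1)[C@@H](O)C2 | intermediate
17 | 8-bromo-4β-(2-ethoxyethoxy)-5,7,3',4'-tetra-O-benzylcatechin | c1ccccc1COc1cc(OCc2ccccc2)c2c(c1Br)O[C@H](c1ccc(OCc3ccccc3)c(OCc3ccccc3)c1)[C@@H](O)[C@H]2OCCOCC | intermediate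
18 | (−)-epicatechin | Oc1cc(O)c2c(c1)O[C@H](c1ccc(O)c(O)c1)[C@H](O)C2 | starting material
19 | 5,7,3',4'-tetra-O-benzyl-(−)-epicatechin | c1ccccc1COc1cc(OCc2ccccc2)c2c(c1)O[C@H](c1ccc(OCc3ccccc3)c(OCc3ccccc3)c1)[C@H](O)C2 | intermediate
20 | 8-bromo-5,7,3',4'-tetra-O-benzylepicatechin | c1ccccc1COc1cc(OCc2ccccc2)c2c(c1Br)O[C@H](c1ccc(OCc3ccccc3)c(OCc3ccccc3)c1)[C@H](O)C2 | intermediate
21 | 8-bromo-4β-(2-ethoxyethoxy)-5,7,3',4'-tetra-O-benzylepicatechin | c1ccccc1COc1cc(OCc2ccccc2)c2c(c1Br)O[C@H](c1ccc(OCc3ccccc3)c(OCc3ccccc3)c1)[C@H](O)[C@H]2OCCOCC | intermediate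
22 | 4β-(benzylsulfanyl)-8-bromo-5,7,3',4'-tetra-O-benzylepicatechin | c1ccccc1COc1cc(OCc2ccccc2)c2c(c1Br)O[C@H](c1ccc(OCc3ccccc3)c(OCc3ccccc3)c1)[C@H](O)[C@H]2SCc1ccccc1 | intermediate
23 | [8-bromo-5,7,3',4'-tetra-O-benzylcatechin]-(4α→6)-[4β-(benzylsulfanyl)-8-bromo-5,7,3',4'-tetra-O-benzylepicatechin] | c1ccccc1COc1cc(OCc2ccccc2)c2c(c1Br)O[C@H](c1ccc(OCc3ccccc3)c(OCc3ccccc3)c1)[C@@H](O)[C@@H]2c1c(OCc2ccccc2)c(Br)c2c(c1OCc3ccccc3)[C@H](SCc1ccccc1)[C@@H](O)[C@@H](c1ccc(OCc3ccccc3)c(OCc3ccccc3)c1)O2 | intermediate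
24 | hexadeca-O-benzyl derivative of the target with the top two units C8-brominated | c1ccccc1COc1cc(OCc2ccccc2)c2c(c1Br)O[C@H](c1ccc(OCc3ccccc3)c(OCc3ccccc3)c1)[C@@H](O)[C@@H]2c1c(OCc2ccccc2)c(Br)c2c(c1OCc3ccccc3)[C@H](c1c(OCc3ccccc3)cc(OCc3ccccc3)c3c1O[C@H](c1ccc(OCc4ccccc4)c(OCc4ccccc4)c1)[C@H](O)[C@H]3c1c(OCc3ccccc3)cc(OCc3ccccc3)c3c1O[C@H](c1ccc(OCc4ccccc4)c(OCc4ccccc4)c1)[C@H](O)C3)[C@@H](O)[C@@H](c1ccc(OCc3ccccc3)c(OCc3ccccc3)c1)O2 | intermediate
25 | CNP0228086.1 | Oc1cc(O)c2c(c1)O[C@H](c1ccc(O)c(O)c1)[C@@H](O)[C@@H]2c1c(O)cc2c(c1O)[C@H](c1c(O)cc(O)c3c1O[C@H](c1ccc(O)c(O)c1)[C@H](O)[C@H]3c1c(O)cc(O)c3c1O[C@H](c1ccc(O)c(O)c1)[C@H](O)C3)[C@@H](O)[C@@H](c1ccc(O)c(O)c1)O2 | target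

**Count and risks**

Total: 19 steps. Longest linear sequence: 9 steps (5 → 6 → 7 → 8 → 9 → 10 → 11 → 13 → 24 → 25, i.e. steps 3 to 9, 18 and 19).

Step 9 (double cyclisation). The ionised internal oxirane may alkylate the electron-rich ring A of a second molecule instead of closing, a free benzylic cation may lose the anti course and erode the C4 configuration, or the terminal oxirane may undergo hydride shift or 5-exo opening. The fallback makes the same dimer by cation chemistry on a preformed flavan. It sets out from 19, which DDQ and 2-ethoxyethanol in CH2Cl2 should convert into 4β-(2-ethoxyethoxy)-5,7,3',4'-tetra-O-benzylepicatechin F1. Catalytic TMSOTf at −78 °C should then ionise F1 in the presence of a several-fold excess of 19, whose C8 attacks the cation trans to the 3-hydroxyl. This returns to the route at 13.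

Step 8 (second Mitsunobu). The benzylic carbinol or the very electron-rich oxirane may ionise during etherification, leading to loss of inversion, C-alkylation of the phenol or decomposition. The fallback reverses the order of bond formation at unit 3 and makes the C–C bond before the C–O bond. It sets out from 10 and 1: under a mild Lewis acid such as Sc(OTf)3 (cat.) in CH2Cl2 at −40 °C, the ortho carbon of phenol 1 should open the internal oxirane at its benzylic carbon with inversion. The product is the C-arylated triol 1-[3,4-bis(benzyloxy)phenyl]-3-[4,6-bis(benzyloxy)-2-hydroxyphenyl]-3-[2,4-bis(benzyloxy)-6-{(R)-[3,4-bis(benzyloxy)phenyl][(2R)-oxiran-2-yl]methoxy}phenyl]propane-1,2-diol F2. An intramolecular Mitsunobu reaction (PPh3, DIAD, THF) should then let the phenol displace the benzylic carbinol with inversion and close the pyran ring. This returns to the route at 12, which BF3·OEt2 cyclises to 13 as in the second half of step 9.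

Step 6 (enone epoxidation). Oxygen transfer to the hindered, strongly donor-substituted β-carbon may be slow or poorly face-selective, and hydroperoxide may attack the terminal oxirane during a long reaction. The fallback replaces nucleophilic epoxidation by a hydroxyl-directed electrophilic one. It sets out from 8: Corey–Bakshi–Shibata reduction (the oxazaborolidine enantiomer that delivers the R carbinol, catecholborane, toluene, −78 °C) should give (R,E)-1-[3,4-bis(benzyloxy)phenyl]-3-[2,4-bis(benzyloxy)-6-{(R)-[3,4-bis(benzyloxy)phenyl][(2R)-oxiran-2-yl]methoxy}phenyl]prop-2-en-1-ol F3. Sharpless epoxidation of F3 with Ti(OiPr)4, L-(+)-DIPT and TBHP at −20 °C is the matched pair and should give the erythro epoxy alcohol directly. This returns to the route at 10.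

**Further compounds**

F1 | step 9 | 4β-(2-ethoxyethoxy)-5,7,3',4'-tetra-O-benzylepicatechin | c1ccccc1COc1cc(OCc2ccccc2)c2c(c1)O[C@H](c1ccc(OCc3ccccc3)c(OCc3ccccc3)c1)[C@H](O)[C@H]2OCCOCC
F2 | step 8 | 1-[3,4-bis(benzyloxy)phenyl]-3-[4,6-bis(benzyloxy)-2-hydroxyphenyl]-3-[2,4-bis(benzyloxy)-6-{(R)-[3,4-bis(benzyloxy)phenyl][(2R)-oxiran-2-yl]methoxy}phenyl]propane-1,2-diol (C1 and C2 as in 10, C3 inverted) | O[C@@H](c1ccc(OCc2ccccc2)c(OCc2ccccc2)c1)[C@H](O)[C@@H](c1c(OCc2ccccc2)cc(OCc2ccccc2)cc1O[C@H](c1ccc(OCc2ccccc2)c(OCc2ccccc2)c1)[C@H]1CO1)c1c(O)cc(OCc2ccccc2)cc1OCc2ccccc2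
F3 | step 6 | (R,E)-1-[3,4-bis(benzyloxy)phenyl]-3-[2,4-bis(benzyloxy)-6-{(R)-[3,4-bis(benzyloxy)phenyl][(2R)-oxiran-2-yl]methoxy}phenyl]prop-2-en-1-ol | O[C@@H](c1ccc(OCc2ccccc2)c(OCc2ccccc2)c1)/C=C/c1c(OCc2ccccc2)cc(OCc2ccccc2)cc1O[C@H](c1ccc(OCc2ccccc2)c(OCc2ccccc2)c1)[C@H]1CO1
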